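**Plan**

1. Retrosynthetic cuts, in order: the gallate ester C–O at lower C3; then, together, upper C4–C4a and lower O1–C2 (both pyran rings); then lower C6–upper C4 (aryllithium + aldehyde), upper O1–C2 (phenoxide + cis-glycidate), lower C3–C4 (acetylide + aldehyde) and lower C4–C4a (formylation).
2. Forward: the upper chain (C2–C4 with ring B and the phloroglucinol ether) and the lower phenol with its cis-epoxide side chain are built open-chain and joined at upper C4. Only then are upper ring C and lower ring C closed, in that order, in one flask; galloylation and hydrogenolysis finish.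
3. Enabling feature: lower C6, the carbon that carries upper C4, is para to lower C8a–O1 on lower ring A. Loss of water at upper C4 therefore gives a para-quinone methide of lower ring A, and when upper ring A adds to it, lower ring A becomes again the C8a phenol that closes lower ring C onto the epoxide.
4. Stereochemistry: upper C2/C3 and lower C2/C3 come from two (S,S)-(salen)MnCl epoxidations of (Z)-alkenes, each cis-epoxide being opened with inversion at its benzylic carbon by an aryl oxygen (both halves 2R,3R, 2,3-cis). Upper C4 is set in the key step, trans to the C3 benzyloxy group, by allylic strain in the quinone methide.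

Key step: step 16

Remark: 1, 4 and 25 are taken as purchasable; (salen)MnCl is chloro[N,N'-bis(3,5-di-tert-butylsalicylidene)cyclohexane-1,2-diaminato]manganese, C36H52ClMnN2O2, whose (S,S)-form is assumed, by analogy with cis-β-methylstyrene and cis-cinnamates, to make the benzylic epoxide carbon S (the (R,R)-form would be used in steps 2 and 13 if the sense proved opposite); flavan numbering is used for both halves (upper = unit linked through C4, lower = galloylated unit).

**Route**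

Step 1
Reactants: 1 3,4,5-tris(benzyloxy)benzaldehyde
Product: 2 methyl (2Z)-3-[3,4,5-tris(benzyloxy)phenyl]prop-2-enoate
Conditions: (CF3CH2O)2P(O)CH2CO2Me, KN(SiMe3)2, 18-crown-6, THF, −78 °C
Reagents that add atoms: methyl bis(2,2,2-trifluoroethyl)phosphonoacetate, COC(=O)CP(=O)(OCC(F)(F)F)OCC(F)(F)F
Why: Still–Gennari olefination: the electron-poor trifluoroethyl phosphonate makes oxaphosphetane collapse faster than equilibration, so an aromatic aldehyde should give the (Z)-enoate that the cis-epoxide requires.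

Step 2
Reactants: 2 methyl (2Z)-3-[3,4,5-tris(benzyloxy)phenyl]prop-2-enoate
Product: 3 methyl (2S,3S)-3-[3,4,5-tris(benzyloxy)phenyl]oxirane-2-carboxylate (cis)
Conditions: (S,S)-(salen)MnCl (6 mol %), NaOCl (aq, pH 11.3), 4-phenylpyridine N-oxide, CH2Cl2, 4 °C
Reagents that add atoms: sodium hypochlorite, [Na+].[O-]Cl
Why: Jacobsen epoxidation of a cis-cinnamate ester, a standard substrate class, in which the (S,S)-ligand is expected to deliver oxygen to the face that makes the benzylic carbon S; any trans-epoxide from stepwise collapse is removed by chromatography.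

Step 3
Reactants: 3 methyl (2S,3S)-3-[3,4,5-tris(benzyloxy)phenyl]oxirane-2-carboxylate; 4 3,5-bis(benzyloxy)phenol
Product: 5 methyl (2S,3R)-3-[3,5-bis(benzyloxy)phenoxy]-2-hydroxy-3-[3,4,5-tris(benzyloxy)phenyl]propanoate
Conditions: Cs2CO3 (0.3 equiv), DMF, 45 °C
Reagents that add atoms: none
Why: Base-mediated opening of a 2,3-epoxy ester by a phenoxide: attack occurs at the benzylic C3 remote from the ester with inversion (SN2), so the cis-epoxide should give the syn aryl ether, which forms upper O1–C2 and fixes upper C2 and C3.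

Step 4
Reactants: 5 methyl (2S,3R)-3-[3,5-bis(benzyloxy)phenoxy]-2-hydroxy-3-[3,4,5-tris(benzyloxy)phenyl]propanoate
Product: 6 methyl (2S,3R)-2-(benzyloxy)-3-[3,5-bis(benzyloxy)phenoxy]-3-[3,4,5-tris(benzyloxy)phenyl]propanoate
Conditions: BnBr, Ag2O, 4 Å MS, CH2Cl2, rt, dark
Reagents that add atoms: benzyl bromide, BrCc1ccccc1
Why: Silver-oxide-mediated O-benzylation (Williamson type without a free alkoxide), chosen because a strong base could eliminate the β-aryloxy group or epimerise the α-carbon.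

Step 5
Reactants: 6 methyl (2S,3R)-2-(benzyloxy)-3-[3,5-bis(benzyloxy)phenoxy]-3-[3,4,5-tris(benzyloxy)phenyl]propanoate
Product: 7 (2S,3R)-2-(benzyloxy)-3-[3,5-bis(benzyloxy)phenoxy]-3-[3,4,5-tris(benzyloxy)phenyl]propanal
Conditions: i-Bu2AlH (1.1 equiv), toluene/CH2Cl2, −78 °C; MeOH, then aq KNaC4H4O6
Reagents that add atoms: none
Why: Partial reduction of an ester with i-Bu2AlH: the α-alkoxy-stabilised aluminium hemiacetal persists at −78 °C and releases the aldehyde only on work-up, and the aldehyde is used at once to avoid epimerisation.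

Step 6
Reactants: 4 3,5-bis(benzyloxy)phenol
Product: 8 [3,5-bis(benzyloxy)phenoxy]tri(propan-2-yl)silane
Conditions: i-Pr3SiCl, imidazole, DMF, rt
Reagents that add atoms: chlorotri(propan-2-yl)silane, CC(C)[Si](Cl)(C(C)C)C(C)C
Why: Standard silylation of a phenol; the bulky triisopropylsilyl ether survives alkyllithiums, Vilsmeier conditions and trifluoroacetic acid and does not direct metalation to its own ortho positions.

Step 7
Reactants: 8 [3,5-bis(benzyloxy)phenoxy]tri(propan-2-yl)silane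
Product: 10 [4-bromo-3,5-bis(benzyloxy)phenoxy]tri(propan-2-yl)silane, via 4-lithio silyl ether 9 (not isolated)
Conditions: n-BuLi, THF, 0 °C, 1 h; then BrCH2CH2Br, −78 °C to rt
Reagents that add atoms: 1,2-dibromoethane, BrCCBr
Why: Directed ortho-metalation then bromination: the C–H flanked by two benzyloxy groups is removed through double coordination of lithium while the silyl ether shields its neighbours, so bromine enters para to the silyloxy group at the future lower C6.

Step 8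
Reactants: 10 [4-bromo-3,5-bis(benzyloxy)phenoxy]tri(propan-2-yl)silane
Product: 12 3-bromo-2,4-bis(benzyloxy)-6-[(triisopropylsilyl)oxy]benzaldehyde, via aryl iminium chloride 11 (not isolated)
Conditions: POCl3, DMF, 0 °C to rt; then ice-water
Reagents that add atoms: N,N-dimethylformamide, CN(C)C=O; water, O
Why: Vilsmeier–Haack formylation: the two free ring positions are equivalent and each is ortho/para to three oxygen donors, so the chloroiminium ion can only enter ortho to the silyloxy group, installing the future lower C4.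

Step 9
Reactants: 1 3,4,5-tris(benzyloxy)benzaldehyde
Product: 13 1,2,3-tris(benzyloxy)-5-ethynylbenzene
Conditions: MeC(O)C(N2)P(O)(OMe)2, K2CO3, MeOH/THF, rt
Reagents that add atoms: dimethyl (1-diazo-2-oxopropyl)phosphonate, COP(=O)(OC)C(=[N+]=[N-])C(C)=O
Why: Ohira–Bestmann (Seyferth–Gilbert) homologation of an aromatic aldehyde to the terminal alkyne under mild carbonate conditions that leave benzyl ethers untouched.

Step 10
Reactants: 13 1,2,3-tris(benzyloxy)-5-ethynylbenzene; 12 3-bromo-2,4-bis(benzyloxy)-6-[(triisopropylsilyl)oxy]benzaldehyde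
Product: 15 (1RS)-1-{3-bromo-2,4-bis(benzyloxy)-6-[(triisopropylsilyl)oxy]phenyl}-3-[3,4,5-tris(benzyloxy)phenyl]prop-2-yn-1-ol, via lithium acetylide 14 (not isolated)
Conditions: n-BuLi, THF, −78 °C; then 12, −78 °C; AcOH quench at −78 °C
Reagents that add atoms: none
Why: 1,2-Addition of a lithium acetylide to a non-enolisable aromatic aldehyde forms lower C3–C4; the acetylide does not exchange with the aryl bromide, and the cold acidic quench prevents silyl migration to the new alkoxide.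

Step 11
Reactants: 15 (1RS)-1-{3-bromo-2,4-bis(benzyloxy)-6-[(triisopropylsilyl)oxy]phenyl}-3-[3,4,5-tris(benzyloxy)phenyl]prop-2-yn-1-ol
Product: 16 {4-bromo-3,5-bis(benzyloxy)-2-[3-(3,4,5-tris(benzyloxy)phenyl)prop-2-yn-1-yl]phenoxy}tri(propan-2-yl)silane
Conditions: Et3SiH, CF3CO2H, CH2Cl2, −40 to 0 °C
Reagents that add atoms: none
Why: Ionic hydrogenation (reductive deoxygenation): acid ionises the carbinol to a cation stabilised by the 2,4,6-trioxygenated ring, and Et3SiH delivers hydride to that benzylic carbon, not to the remote alkyne terminus, so the propargylic methylene results.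

Step 12
Reactants: 16 {4-bromo-3,5-bis(benzyloxy)-2-[3-(3,4,5-tris(benzyloxy)phenyl)prop-2-yn-1-yl]phenoxy}tri(propan-2-yl)silane
Product: 17 {4-bromo-3,5-bis(benzyloxy)-2-[(2Z)-3-(3,4,5-tris(benzyloxy)phenyl)prop-2-en-1-yl]phenoxy}tri(propan-2-yl)silane
Conditions: H2 (1 atm), Pd/CaCO3 poisoned with Pb(OAc)2 (Lindlar catalyst), quinoline, EtOAc, rt
Reagents that add atoms: none
Why: Lindlar semi-hydrogenation: syn delivery of one equivalent of hydrogen on lead-poisoned palladium gives the (Z)-alkene, and aryl bromide and benzyl ethers are inert under these mild conditions.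

Step 13
Reactants: 17 {4-bromo-3,5-bis(benzyloxy)-2-[(2Z)-3-(3,4,5-tris(benzyloxy)phenyl)prop-2-en-1-yl]phenoxy}tri(propan-2-yl)silane
Product: 18 [4-bromo-3,5-bis(benzyloxy)-2-({(2R,3S)-3-[3,4,5-tris(benzyloxy)phenyl]oxiran-2-yl}methyl)phenoxy]tri(propan-2-yl)silane (cis-epoxide)
Conditions: (S,S)-(salen)MnCl (5 mol %), mCPBA, N-methylmorpholine N-oxide, CH2Cl2, −78 °C
Reagents that add atoms: 3-chloroperoxybenzoic acid, OOC(=O)c1cccc(Cl)c1
Why: Jacobsen epoxidation in its low-temperature peracid/N-oxide form: a cis-β-substituted styrene is the best substrate class, the (S,S)-ligand is expected to make the benzylic carbon S as in step 2, and the anhydrous oxidant avoids the ring chlorination that hypochlorite could cause.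

Step 14
Reactants: 18 cis-epoxide aryl bromide; 7 (2S,3R)-2-(benzyloxy)-3-[3,5-bis(benzyloxy)phenoxy]-3-[3,4,5-tris(benzyloxy)phenyl]propanal
Product: 20 silyl-protected C4 carbinol (both C4 epimers; full name in the compound list), via aryllithium 19 (not isolated)
Conditions: n-BuLi (1.05 equiv), THF, −78 °C, 10 min; then 7, −78 °C; AcOH quench at −78 °C
Reagents that add atoms: none
Why: Bromine–lithium exchange then 1,2-addition to an aldehyde forms lower C6–upper C4: exchange at −78 °C outruns attack on the epoxide, which the lithiated carbon cannot reach within the molecule, and the new carbinol centre needs no control because step 16 erases it.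

Step 15
Reactants: 20 silyl-protected C4 carbinol
Product: 21 phenolic cis-epoxide carbinol (both C4 epimers; full name in the compound list)
Conditions: Bu4NF, AcOH (1:1), THF, 0 °C; crude product taken on
Reagents that add atoms: none
Why: Fluoride-mediated desilylation buffered with acetic acid frees the phenol without a phenoxide that could open the epoxide by the 5-exo path.

Step 16
Reactants: 21 phenolic cis-epoxide carbinol
Product: 24 undeca-O-benzyl dimer (free lower 3-OH), via para-quinone methide 22 (not isolated), via ring-closed phenol epoxide 23 (not isolated)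
Conditions: (+)-camphor-10-sulfonic acid (0.2 equiv), 4 Å MS, CH2Cl2 (0.005 M), −40 to 0 °C; Et3N quench
Reagents that add atoms: none
Why: Proposed new method: catalytic acid removes the carbinol hydroxyl as water with the push of the para hydroxyl and gives para-quinone methide 22 (or its protonated form); the ortho carbon of the 3,5-bis(benzyloxy)phenyl ether adds to the exocyclic carbon, which forms upper C4–C4a and returns lower ring A to phenol 23, and this phenol then attacks the acid-activated epoxide at its benzylic carbon to form lower O1–C2. The closest known reaction types are 1,6-additions of electron-rich arenes to para-quinone methides, Friedel–Crafts closures of electron-rich benzylic alcohols to 4-arylchromans, and acid-catalysed 6-endo openings of aryl epoxides by an ortho-tethered phenol; what is new is their coupling through one phenol in one flask. Upper ring C closes in a 6-exo-trig mode at the exocyclic quinone methide carbon (the arene reacting through its ortho carbon), and lower ring C closes by a 6-endo-tet opening of the epoxide. Upper C4 is controlled by the C3 stereocentre: allylic 1,3-strain with the flanking benzyloxy groups of lower ring A holds C3–H in the plane of the quinone methide, so the arene tethered through C2 can only reach the face opposite the C3 benzyloxy group, and both carbinol epimers should give the 3,4-trans (4β) bond. Lower C2 is controlled by stereospecific inversion of the (S)-benzylic epoxide carbon while lower C3 keeps the epoxide configuration, so the cis-epoxide should give the 2,3-cis ring with a free 3-hydroxyl. The step needs six-ring closure by the phloroglucinol ether to beat indane formation by ring B and intermolecular capture (secured by its three ortho/para oxygen donors and high dilution), and it needs backside, endo-selective epoxide opening without a free cation or 5-exo attack (secured by the 3,4,5-tris(benzyloxy)phenyl group, whose meta oxygens are inductively withdrawing, so the benzylic carbon is activated but should not ionise under catalytic sulfonic acid at low temperature).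

Step 17
Reactants: 24 undeca-O-benzyl dimer (free lower 3-OH); 25 3,4,5-tris(benzyloxy)benzoyl chloride
Product: 26 tetradeca-O-benzyl epigallocatechin-(4β→6)-epigallocatechin 3-O-gallate
Conditions: DMAP, Et3N, CH2Cl2, 0 °C to rt
Reagents that add atoms: none
Why: DMAP-catalysed acylation of the only free hydroxyl (axial, lower C3) by the acid chloride, the standard way to galloylate 2,3-cis flavan-3-ols, with no change at any stereocentre.

Step 18
Reactants: 26 tetradeca-O-benzyl epigallocatechin-(4β→6)-epigallocatechin 3-O-gallate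
Product: 27 (−)-epigallocatechin-(4β→6)-(−)-epigallocatechin 3-O-gallate (gallate on the lower unit), the target
Conditions: H2 (1 atm), Pd(OH)2/C, THF/MeOH/H2O, rt
Reagents that add atoms: none
Why: Catalytic hydrogenolysis of all fourteen benzyl ethers under neutral conditions, which leaves the ester, the interflavan C4–C6 bond and the five stereocentres untouched.

**Compound list**

1 | 3,4,5-tris(benzyloxy)benzaldehyde | O=Cc1cc(OCc2ccccc2)c(OCc2ccccc2)c(OCc2ccccc2)c1 | starting material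
2 | methyl (2Z)-3-[3,4,5-tris(benzyloxy)phenyl]prop-2-enoate | COC(=O)/C=C\c1cc(OCc2ccccc2)c(OCc2ccccc2)c(OCc2ccccc2)c1 | intermediate
3 | methyl (2S,3S)-3-[3,4,5-tris(benzyloxy)phenyl]oxirane-2-carboxylate (cis) | COC(=O)[C@H]1O[C@H]1c1cc(OCc2ccccc2)c(OCc2ccccc2)c(OCc2ccccc2)c1 | intermediate
4 | 3,5-bis(benzyloxy)phenol | Oc1cc(OCc2ccccc2)cc(OCc2ccccc2)c1 | starting material
5 | methyl (2S,3R)-3-[3,5-bis(benzyloxy)phenoxy]-2-hydroxy-3-[3,4,5-tris(benzyloxy)phenyl]propanoate | COC(=O)[C@@H](O)[C@@H](c1cc(OCc2ccccc2)c(OCc2ccccc2)c(OCc2ccccc2)c1)Oc1cc(OCc2ccccc2)cc(OCc2ccccc2)c1 | intermediate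
6 | methyl (2S,3R)-2-(benzyloxy)-3-[3,5-bis(benzyloxy)phenoxy]-3-[3,4,5-tris(benzyloxy)phenyl]propanoate | COC(=O)[C@@H](OCc1ccccc1)[C@@H](c1cc(OCc2ccccc2)c(OCc2ccccc2)c(OCc2ccccc2)c1)Oc1cc(OCc2ccccc2)cc(OCc2ccccc2)c1 | intermediate
7 | (2S,3R)-2-(benzyloxy)-3-[3,5-bis(benzyloxy)phenoxy]-3-[3,4,5-tris(benzyloxy)phenyl]propanal | O=C[C@@H](OCc1ccccc1)[C@@H](c1cc(OCc2ccccc2)c(OCc2ccccc2)c(OCc2ccccc2)c1)Oc1cc(OCc2ccccc2)cc(OCc2ccccc2)c1 | intermediate
8 | [3,5-bis(benzyloxy)phenoxy]tri(propan-2-yl)silane | CC(C)[Si](Oc1cc(OCc2ccccc2)cc(OCc2ccccc2)c1)(C(C)C)C(C)C | intermediate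
9 | {2,6-bis(benzyloxy)-4-[(triisopropylsilyl)oxy]phenyl}lithium | [Li]c1c(OCc2ccccc2)cc(O[Si](C(C)C)(C(C)C)C(C)C)cc1OCc1ccccc1 | intermediate (not isolated)
10 | [4-bromo-3,5-bis(benzyloxy)phenoxy]tri(propan-2-yl)silane | CC(C)[Si](Oc1cc(OCc2ccccc2)c(Br)c(OCc2ccccc2)c1)(C(C)C)C(C)C | intermediate
11 | ({3-bromo-2,4-bis(benzyloxy)-6-[(triisopropylsilyl)oxy]phenyl}methylidene)dimethylammonium chloride | C[N+](C)=Cc1c(O[Si](C(C)C)(C(C)C)C(C)C)cc(OCc2ccccc2)c(Br)c1OCc1ccccc1.[Cl-] | intermediate (not isolated)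
12 | 3-bromo-2,4-bis(benzyloxy)-6-[(triisopropylsilyl)oxy]benzaldehyde | O=Cc1c(O[Si](C(C)C)(C(C)C)C(C)C)cc(OCc2ccccc2)c(Br)c1OCc1ccccc1 | intermediate
13 | 1,2,3-tris(benzyloxy)-5-ethynylbenzene | C#Cc1cc(OCc2ccccc2)c(OCc2ccccc2)c(OCc2ccccc2)c1 | intermediate
14 | lithium [3,4,5-tris(benzyloxy)phenyl]acetylide | [Li]C#Cc1cc(OCc2ccccc2)c(OCc2ccccc2)c(OCc2ccccc2)c1 | intermediate (not isolated)
15 | (1RS)-1-{3-bromo-2,4-bis(benzyloxy)-6-[(triisopropylsilyl)oxy]phenyl}-3-[3,4,5-tris(benzyloxy)phenyl]prop-2-yn-1-ol | OC(C#Cc1cc(OCc2ccccc2)c(OCc2ccccc2)c(OCc2ccccc2)c1)c1c(O[Si](C(C)C)(C(C)C)C(C)C)cc(OCc2ccccc2)c(Br)c1OCc1ccccc1 | intermediate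
16 | {4-bromo-3,5-bis(benzyloxy)-2-[3-(3,4,5-tris(benzyloxy)phenyl)prop-2-yn-1-yl]phenoxy}tri(propan-2-yl)silane | CC(C)[Si](Oc1cc(OCc2ccccc2)c(Br)c(OCc2ccccc2)c1CC#Cc1cc(OCc2ccccc2)c(OCc2ccccc2)c(OCc2ccccc2)c1)(C(C)C)C(C)C | intermediate
17 | {4-bromo-3,5-bis(benzyloxy)-2-[(2Z)-3-(3,4,5-tris(benzyloxy)phenyl)prop-2-en-1-yl]phenoxy}tri(propan-2-yl)silane | CC(C)[Si](Oc1cc(OCc2ccccc2)c(Br)c(OCc2ccccc2)c1C/C=C\c1cc(OCc2ccccc2)c(OCc2ccccc2)c(OCc2ccccc2)c1)(C(C)C)C(C)C | intermediate
18 | [4-bromo-3,5-bis(benzyloxy)-2-({(2R,3S)-3-[3,4,5-tris(benzyloxy)phenyl]oxiran-2-yl}methyl)phenoxy]tri(propan-2-yl)silane (cis-epoxide) | CC(C)[Si](Oc1cc(OCc2ccccc2)c(Br)c(OCc2ccccc2)c1C[C@H]1O[C@H]1c1cc(OCc2ccccc2)c(OCc2ccccc2)c(OCc2ccccc2)c1)(C(C)C)C(C)C | intermediate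
19 | [2,6-bis(benzyloxy)-3-({(2R,3S)-3-[3,4,5-tris(benzyloxy)phenyl]oxiran-2-yl}methyl)-4-[(triisopropylsilyl)oxy]phenyl]lithium | CC(C)[Si](Oc1cc(OCc2ccccc2)c([Li])c(OCc2ccccc2)c1C[C@H]1O[C@H]1c1cc(OCc2ccccc2)c(OCc2ccccc2)c(OCc2ccccc2)c1)(C(C)C)C(C)C | intermediate (not isolated)
20 | (1RS,2R,3R)-2-(benzyloxy)-3-[3,5-bis(benzyloxy)phenoxy]-1-[2,6-bis(benzyloxy)-3-({(2R,3S)-3-[3,4,5-tris(benzyloxy)phenyl]oxiran-2-yl}methyl)-4-[(triisopropylsilyl)oxy]phenyl]-3-[3,4,5-tris(benzyloxy)phenyl]propan-1-ol (both epimers at C1 = upper C4) | CC(C)[Si](Oc1cc(OCc2ccccc2)c(C(O)[C@@H](OCc2ccccc2)[C@@H](c2cc(OCc3ccccc3)c(OCc3ccccc3)c(OCc3ccccc3)c2)Oc2cc(OCc3ccccc3)cc(OCc3ccccc3)c2)c(OCc2ccccc2)c1C[C@H]1O[C@H]1c1cc(OCc2ccccc2)c(OCc2ccccc2)c(OCc2ccccc2)c1)(C(C)C)C(C)C | intermediate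
21 | 3,5-bis(benzyloxy)-4-{(1RS,2R,3R)-2-(benzyloxy)-3-[3,5-bis(benzyloxy)phenoxy]-1-hydroxy-3-[3,4,5-tris(benzyloxy)phenyl]propyl}-2-({(2R,3S)-3-[3,4,5-tris(benzyloxy)phenyl]oxiran-2-yl}methyl)phenol (both carbinol epimers) | Oc1cc(OCc2ccccc2)c(C(O)[C@@H](OCc2ccccc2)[C@@H](c2cc(OCc3ccccc3)c(OCc3ccccc3)c(OCc3ccccc3)c2)Oc2cc(OCc3ccccc3)cc(OCc3ccccc3)c2)c(OCc2ccccc2)c1C[C@H]1O[C@H]1c1cc(OCc2ccccc2)c(OCc2ccccc2)c(OCc2ccccc2)c1 | intermediate
22 | para-quinone methide of lower ring A: 3,5-bis(benzyloxy)-4-ylidene-cyclohexa-2,5-dien-1-one carrying the epoxide side chain at C2 and the upper chain C3–C2 on the exocyclic carbon (either alkene geometry) | O=C1C=C(OCc2ccccc2)C(=C[C@@H](OCc2ccccc2)[C@@H](c2cc(OCc3ccccc3)c(OCc3ccccc3)c(OCc3ccccc3)c2)Oc2cc(OCc3ccccc3)cc(OCc3ccccc3)c2)C(OCc2ccccc2)=C1C[C@H]1O[C@H]1c1cc(OCc2ccccc2)c(OCc2ccccc2)c(OCc2ccccc2)c1 | intermediate (not isolated)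
23 | phenol with upper ring C closed (2,3-cis-3,4-trans hexa-O-benzyl flavan attached through C4) and the cis-epoxide intact | Oc1cc(OCc2ccccc2)c([C@H]2c3c(OCc4ccccc4)cc(OCc4ccccc4)cc3O[C@H](c3cc(OCc4ccccc4)c(OCc4ccccc4)c(OCc4ccccc4)c3)[C@@H]2OCc2ccccc2)c(OCc2ccccc2)c1C[C@H]1O[C@H]1c1cc(OCc2ccccc2)c(OCc2ccccc2)c(OCc2ccccc2)c1 | intermediate (not isolated)
24 | 3,5,7,3',4',5'-hexa-O-benzyl-epigallocatechin-(4β→6)-5,7,3',4',5'-penta-O-benzyl-epigallocatechin (both units 2R,3R; upper 3,4-trans; lower 3-OH free) | O[C@@H]1Cc2c(cc(OCc3ccccc3)c([C@H]3c4c(OCc5ccccc5)cc(OCc5ccccc5)cc4O[C@H](c4cc(OCc5ccccc5)c(OCc5ccccc5)c(OCc5ccccc5)c4)[C@@H]3OCc3ccccc3)c2OCc2ccccc2)O[C@@H]1c1cc(OCc2ccccc2)c(OCc2ccccc2)c(OCc2ccccc2)c1 | intermediate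
25 | 3,4,5-tris(benzyloxy)benzoyl chloride | ClC(=O)c1cc(OCc2ccccc2)c(OCc2ccccc2)c(OCc2ccccc2)c1 | starting material
26 | 24 esterified at lower O3 with 3,4,5-tris(benzyloxy)benzoic acid (tetradeca-O-benzyl target) | O=C(O[C@@H]1Cc2c(cc(OCc3ccccc3)c([C@H]3c4c(OCc5ccccc5)cc(OCc5ccccc5)cc4O[C@H](c4cc(OCc5ccccc5)c(OCc5ccccc5)c(OCc5ccccc5)c4)[C@@H]3OCc3ccccc3)c2OCc2ccccc2)O[C@@H]1c1cc(OCc2ccccc2)c(OCc2ccccc2)c(OCc2ccccc2)c1)c1cc(OCc2ccccc2)c(OCc2ccccc2)c(OCc2ccccc2)c1 | intermediate
27 | (−)-epigallocatechin-(4β→6)-(−)-epigallocatechin 3-O-gallate (gallate on the lower unit) | O=C(O[C@@H]1Cc2c(cc(O)c([C@H]3c4c(O)cc(O)cc4O[C@H](c4cc(O)c(O)c(O)c4)[C@@H]3O)c2O)O[C@@H]1c1cc(O)c(O)c(O)c1)c1cc(O)c(O)c(O)c1 | target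

**Step count and risks**

Total steps: 18. Longest linear sequence: 12 steps (6, 7, 8, 10, 11, 12, 13, 14, 15, 16, 17, 18).

Step 16 (Proposed new method). The two ring closures may fall out of step: the epoxide may ionise, rearrange to a ketone or be opened by a stray nucleophile before lower ring A is a phenol again, or the quinone methide may be captured intermolecularly. The fallback uncouples the two closures with known reactions and sets out from 18. Buffered Bu4NF/AcOH frees 4-bromo-3,5-bis(benzyloxy)-2-({(2R,3S)-3-[3,4,5-tris(benzyloxy)phenyl]oxiran-2-yl}methyl)phenol F1. Catalytic camphorsulfonic acid in CH2Cl2 then closes lower ring C by 6-endo epoxide opening to (2R,3R)-6-bromo-5,7-bis(benzyloxy)-2-[3,4,5-tris(benzyloxy)phenyl]chroman-3-ol F2. Two equivalents of n-BuLi at −78 °C give the lithium alkoxide aryllithium F3, which adds to aldehyde 7 to give the diol (2R,3R)-5,7-bis(benzyloxy)-6-{(1RS,2R,3R)-2-(benzyloxy)-3-[3,5-bis(benzyloxy)phenoxy]-1-hydroxy-3-[3,4,5-tris(benzyloxy)phenyl]propyl}-2-[3,4,5-tris(benzyloxy)phenyl]chroman-3-ol F4. BF3·OEt2 in CH2Cl2 at −78 °C then closes upper ring C by Friedel–Crafts alkylation of the phloroglucinol ether with the trioxygenated benzylic alcohol, and the route is rejoined at 24.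

Step 14. The hindered, basic aryllithium may deprotonate the aldehyde at its α-carbon in place of adding to the carbonyl, which would lead to β-elimination of the aryloxide or epimerisation at upper C3. The fallback changes the electrophile and its oxidation level and sets out from 6 (with 18). MeNH(OMe)·HCl and i-PrMgCl in THF at −20 °C convert 6 into the Weinreb amide (2S,3R)-2-(benzyloxy)-3-[3,5-bis(benzyloxy)phenoxy]-N-methoxy-N-methyl-3-[3,4,5-tris(benzyloxy)phenyl]propanamide F5. Aryllithium 19 (from 18 and n-BuLi) adds once to give, after a cold AcOH quench, the aryl ketone (2S,3R)-2-(benzyloxy)-3-[3,5-bis(benzyloxy)phenoxy]-1-[2,6-bis(benzyloxy)-3-({(2R,3S)-3-[3,4,5-tris(benzyloxy)phenyl]oxiran-2-yl}methyl)-4-[(triisopropylsilyl)oxy]phenyl]-3-[3,4,5-tris(benzyloxy)phenyl]propan-1-one F6. NaBH4 in MeOH/THF at 0 °C reduces the ketone to the carbinol epimers, and the route is rejoined at 20.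

Step 3. Regio- or stereocontrol may be lost in the epoxide opening: attack at C2, C-alkylation by the ambident phenoxide, or base-induced elimination of the aryloxide from the α-hydroxy ester. The fallback removes the ester before the opening and sets out from 3. NaBH4 in MeOH at 0 °C gives the cis-epoxy alcohol {(2R,3S)-3-[3,4,5-tris(benzyloxy)phenyl]oxiran-2-yl}methanol F7. The sodium phenoxide of 4 (NaOH, aqueous dioxane, 70 °C) opens it at the benzylic carbon with inversion to (2R,3R)-3-[3,5-bis(benzyloxy)phenoxy]-3-[3,4,5-tris(benzyloxy)phenyl]propane-1,2-diol F8. PhCH(OMe)2 and catalytic camphorsulfonic acid give the benzylidene acetal (4R)-4-{(R)-[3,5-bis(benzyloxy)phenoxy][3,4,5-tris(benzyloxy)phenyl]methyl}-2-phenyl-1,3-dioxolane F9. i-Bu2AlH in CH2Cl2 opens the acetal at the less hindered oxygen to (2R,3R)-2-(benzyloxy)-3-[3,5-bis(benzyloxy)phenoxy]-3-[3,4,5-tris(benzyloxy)phenyl]propan-1-ol F10. Dess–Martin oxidation then gives the aldehyde, and the route is rejoined at 7.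

**Further compounds**

F1 | step 16 | 4-bromo-3,5-bis(benzyloxy)-2-({(2R,3S)-3-[3,4,5-tris(benzyloxy)phenyl]oxiran-2-yl}methyl)phenol | Oc1cc(OCc2ccccc2)c(Br)c(OCc2ccccc2)c1C[C@H]1O[C@H]1c1cc(OCc2ccccc2)c(OCc2ccccc2)c(OCc2ccccc2)c1
F2 | step 16 | (2R,3R)-6-bromo-5,7-bis(benzyloxy)-2-[3,4,5-tris(benzyloxy)phenyl]chroman-3-ol | O[C@@H]1Cc2c(cc(OCc3ccccc3)c(Br)c2OCc2ccccc2)O[C@@H]1c1cc(OCc2ccccc2)c(OCc2ccccc2)c(OCc2ccccc2)c1
F3 | step 16 | lithium (2R,3R)-5,7-bis(benzyloxy)-6-lithio-2-[3,4,5-tris(benzyloxy)phenyl]chroman-3-olate | [Li]O[C@@H]1Cc2c(cc(OCc3ccccc3)c([Li])c2OCc2ccccc2)O[C@@H]1c1cc(OCc2ccccc2)c(OCc2ccccc2)c(OCc2ccccc2)c1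
F4 | step 16 | (2R,3R)-5,7-bis(benzyloxy)-6-{(1RS,2R,3R)-2-(benzyloxy)-3-[3,5-bis(benzyloxy)phenoxy]-1-hydroxy-3-[3,4,5-tris(benzyloxy)phenyl]propyl}-2-[3,4,5-tris(benzyloxy)phenyl]chroman-3-ol | O[C@@H]1Cc2c(cc(OCc3ccccc3)c(C(O)[C@@H](OCc3ccccc3)[C@@H](c3cc(OCc4ccccc4)c(OCc4ccccc4)c(OCc4ccccc4)c3)Oc3cc(OCc4ccccc4)cc(OCc4ccccc4)c3)c2OCc2ccccc2)O[C@@H]1c1cc(OCc2ccccc2)c(OCc2ccccc2)c(OCc2ccccc2)c1
F5 | step 14 | (2S,3R)-2-(benzyloxy)-3-[3,5-bis(benzyloxy)phenoxy]-N-methoxy-N-methyl-3-[3,4,5-tris(benzyloxy)phenyl]propanamide | CON(C)C(=O)[C@@H](OCc1ccccc1)[C@@H](c1cc(OCc2ccccc2)c(OCc2ccccc2)c(OCc2ccccc2)c1)Oc1cc(OCc2ccccc2)cc(OCc2ccccc2)c1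
F6 | step 14 | (2S,3R)-2-(benzyloxy)-3-[3,5-bis(benzyloxy)phenoxy]-1-[2,6-bis(benzyloxy)-3-({(2R,3S)-3-[3,4,5-tris(benzyloxy)phenyl]oxiran-2-yl}methyl)-4-[(triisopropylsilyl)oxy]phenyl]-3-[3,4,5-tris(benzyloxy)phenyl]propan-1-one | CC(C)[Si](Oc1cc(OCc2ccccc2)c(C(=O)[C@@H](OCc2ccccc2)[C@@H](c2cc(OCc3ccccc3)c(OCc3ccccc3)c(OCc3ccccc3)c2)Oc2cc(OCc3ccccc3)cc(OCc3ccccc3)c2)c(OCc2ccccc2)c1C[C@H]1O[C@H]1c1cc(OCc2ccccc2)c(OCc2ccccc2)c(OCc2ccccc2)c1)(C(C)C)C(C)C
F7 | step 3 | {(2R,3S)-3-[3,4,5-tris(benzyloxy)phenyl]oxiran-2-yl}methanol (cis) | OC[C@H]1O[C@H]1c1cc(OCc2ccccc2)c(OCc2ccccc2)c(OCc2ccccc2)c1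
F8 | step 3 | (2R,3R)-3-[3,5-bis(benzyloxy)phenoxy]-3-[3,4,5-tris(benzyloxy)phenyl]propane-1,2-diol | OC[C@@H](O)[C@@H](c1cc(OCc2ccccc2)c(OCc2ccccc2)c(OCc2ccccc2)c1)Oc1cc(OCc2ccccc2)cc(OCc2ccccc2)c1
F9 | step 3 | (4R)-4-{(R)-[3,5-bis(benzyloxy)phenoxy][3,4,5-tris(benzyloxy)phenyl]methyl}-2-phenyl-1,3-dioxolane (both acetal epimers) | O1C[C@@H](OC1c1ccccc1)[C@@H](c1cc(OCc2ccccc2)c(OCc2ccccc2)c(OCc2ccccc2)c1)Oc1cc(OCc2ccccc2)cc(OCc2ccccc2)c1
F10 | step 3 | (2R,3R)-2-(benzyloxy)-3-[3,5-bis(benzyloxy)phenoxy]-3-[3,4,5-tris(benzyloxy)phenyl]propan-1-ol | OC[C@@H](OCc1ccccc1)[C@@H](c1cc(OCc2ccccc2)c(OCc2ccccc2)c(OCc2ccccc2)c1)Oc1cc(OCc2ccccc2)cc(OCc2ccccc2)c1
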